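The time can stay as it is: the green run reads 0% starting material at 20.0 min, the red run reads 0% at 50.0 min, and 1.5 h lies beyond both. The choice for the next flasks is therefore the charge of second substrate, and the number to watch is a split ratio (a selectivity factor): the fraction of the charge found as uncatalysed product over the fraction found as target. Dividing one path by the other takes time out of the reckoning.

| flask | starting material | second substrate | partner | free catalyst | remark | time |
|---|---|---|---|---|---|---|
| green | 0.30 M | 0.54 M | 0.75 M | 1.5 mM | run made earlier |  |
| teal | 0.30 M | 1.1 M | 0.75 M | 1.5 mM | run made earlier |  |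
| red | 0.30 M | 2.1 M | 0.75 M | 1.5 mM | run made earlier |  |
| dusk | 0.30 M | 1.80 M | 0.750 M | 1.5 mM |  | 1.5 h |
| dawn | 0.30 M | 0.600 M | 0.750 M | 1.5 mM |  | 1.5 h |

| run | time / min | starting material / % | uncatalysed product / % | catalyst intermediate A / % | target / % |
|---|---|---|---|---|---|
| green | 20.0 | 0 | 44 | 0 | 52 |
| green | 40.0 | 0 | 45 | 0 | 57 |
| green | 50.0 | 0 | 44 | 0 | 55 |
| green | 80.0 | 0 | 46 | 0 | 53 |
| green | 90.0 | 1 | 45 | 0 | 57 |
| teal | 8.00 | 24 | 43 | 0 | 33 |
| teal | 25.0 | 2 | 54 | 0 | 47 |
| teal | 40.0 | 5 | 53 | 0 | 47 |
| teal | 60.0 | 0 | 58 | 0 | 46 |
| teal | 90.0 | 0 | 55 | 0 | 44 |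
| red | 8.00 | 29 | 46 | 0 | 20 |
| red | 15.0 | 10 | 58 | 1 | 29 |
| red | 25.0 | 4 | 62 | 0 | 31 |
| red | 50.0 | 0 | 66 | 0 | 36 |
| red | 90.0 | 0 | 67 | 0 | 35 |

(standard deviation of a reading: 1.5 percentage points)



* which of these there is most of at the end, counted by the starting material in it, dusk (catalyst intermediate A / uncatalysed product / target / starting material)
* which of these there is most of at the end, counted by the starting material in it, dawn (catalyst intermediate A / uncatalysed product / target / starting material)
* the largest of these amounts at the end, in percent of the starting material charged, dusk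
* the largest of these amounts at the end, in percent of the starting material charged, dawn

From 20.0 min on, green reads a split ratio of 0.818 at 1.80 equivalents of second substrate. From 50.0 min on, red reads 1.87 at 7.00 equivalents. A straight line through these two rises by 0.203 per equivalent. Teal, kept out of the line, reads 1.21 from 40.0 min on, where the line gives 1.20.

The line was read with partner and free catalyst held, so both stay as charged. Dusk, at 6.00 equivalents, gets a ratio of 1.67, which is 62.5% uncatalysed product. Dawn, at 2.00 equivalents, gets 0.858, the split ratio at dawn's charge, uncatalysed product over target, which is 53.8% target. Dawn is the charge to make for target.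

The forecast, from its own line, says uncatalysed product at 63% for dusk and target at 54% for dawn, and calls these “interpolations within the tested range, with the same partner and catalyst loadings”.

Dusk ends with uncatalysed product at 63.0%, dawn with target at 52.8%.

    partner + catalyst intermediate B → free catalyst + second product (k = 0.180 L mol⁻¹ s⁻¹)
    second substrate + free catalyst ⇌ catalyst intermediate B (K = 2.00 L mol⁻¹, k = 1.60 L mol⁻¹ s⁻¹)
    starting material + free catalyst ⇌ catalyst intermediate A (K = 4.80 L mol⁻¹, k = 2.80 L mol⁻¹ s⁻¹)
    partner + catalyst intermediate A → free catalyst + target (k = 11.0 L mol⁻¹ s⁻¹)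
    starting material + partner → uncatalysed product (k = 0.00290 L mol⁻¹ s⁻¹)

In dawn at 0.550 h, starting material goes to catalyst intermediate A at 2.2 times its rate to uncatalysed product, forward step alone. That capture has 96% of its turnover up to 1.5 h behind it by 0.300 h. Partner stands in the uncatalysed step's rate and not in the capture's, so for the neighbour of dawn with 1.3 M of partner, a reckoning that takes free catalyst as in dawn multiplies the carried ratio by the ratio of the partner charges and gets 1.49, or 40.2% target. That flask computes to 39.0% target and 61.0% uncatalysed product.

The data were generated by integration for an exercise, noise included.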